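The synthesis rests on cutting the two ArC–CH2 bonds between C3/C5 of the central acylphloroglucinol ring and the methylene carbons on C3 of the two identical 4-hydroxy-2-pyrone rings. The key step is modelled on the presumed biosynthesis and exploits two features. C3 and C5 are equivalent, OH-flanked, strongly nucleophilic ring carbons. The pyrone C4-OH/C3 enol can expel a leaving group from its C3–CH2 arm to give a quinone-methide-like 3-methylidenepyran-2,4-dione. One operation adds two such electrophiles, the second to the mono-adduct formed in the flask, and completes the unprotected target. The precursors are (R)-2-methylbutanoylphloroglucinol and a zwitterionic pyrone C3 Mannich base.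

Key step: step 5

Assumption: (R)-2-methylbutanoic acid of high enantiomeric purity is taken as a catalogue compound. It is the source of the only stereocentre, which is (R) in the target.

Step 1
Reactants: 1 (R)-2-methylbutanoic acid; 2 phloroglucinol (benzene-1,3,5-triol)
Product: 4 (R)-2-methyl-1-(2,4,6-trihydroxyphenyl)butan-1-one, via (R)-2-methylbutanoyl chloride 3 (not isolated)
Conditions: (COCl)2 (1.0 equiv), DMF (cat.), CH2Cl2, 0 °C to rt; solution then added to 2 (1.1 equiv), AlCl3 (4 equiv), CH2Cl2/MeNO2, 0 °C to rt; aq. HCl
Reagents that add atoms: oxalyl chloride, O=C(Cl)C(=O)Cl (supplies the chlorine of 3; no atom of it remains in 4)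
Why: Vilsmeier-catalysed acid chloride formation followed by Friedel–Crafts C-acylation of the very electron-rich arene should stop at monoacylation because the aluminium-chelated aryl ketone is deactivated, and the stereocentre is carried over from 1 and protected by working at or below room temperature.

Step 2
Reactants: 5 methyl 3-oxopentanoate; 6 N-methoxy-N-methylpropanamide
Product: 7 methyl 4-methyl-3,5-dioxoheptanoate (keto/enol mixture, C4 configurationally labile)
Conditions: LDA (2.2 equiv), THF, 0 °C; then 6, −78 °C to 0 °C; aq. HCl
Reagents that add atoms: none
Why: Claisen-type γ-acylation of a β-keto ester dianion, in which the more reactive C4 carbanion attacks the Weinreb amide and the chelated tetrahedral intermediate holds until the quench, so over-addition and proton transfer to the product are avoided; the new C4 centre is not controlled and becomes sp2 in step 3.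

Step 3
Reactants: 7 methyl 4-methyl-3,5-dioxoheptanoate
Product: 8 6-ethyl-4-hydroxy-5-methyl-2H-pyran-2-one
Conditions: DBU (1.1 equiv), toluene, reflux; 1 M HCl
Reagents that add atoms: none
Why: Base-mediated lactonisation of a 3,5-dioxo ester (C5 enolate oxygen onto the ester carbonyl) is the standard 4-hydroxy-2-pyrone synthesis and is driven by loss of methanol and formation of the stabilised pyronate.

Step 4
Reactants: 8 6-ethyl-4-hydroxy-5-methyl-2H-pyran-2-one; 9 bis(dimethylamino)methane
Product: 10 3-[(dimethylamino)methyl]-6-ethyl-4-hydroxy-5-methyl-2H-pyran-2-one (zwitterionic Mannich base)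
Conditions: 8 added slowly to 9 (3 equiv), CH2Cl2, 0 °C to rt; concentration, trituration with Et2O
Reagents that add atoms: none
Why: Mannich aminomethylation in which the acidic 4-OH protonates the aminal to release CH2=NMe2+, which is taken up by C3 as the only free nucleophilic carbon, while inverse addition under anhydrous conditions keeps amine in excess and suppresses pyrone homocoupling.

Step 5
Reactants: 4 (R)-2-methyl-1-(2,4,6-trihydroxyphenyl)butan-1-one; 10 3-[(dimethylamino)methyl]-6-ethyl-4-hydroxy-5-methyl-2H-pyran-2-one (2.2 equiv)
Product: 13 3,3'-{[2,4,6-trihydroxy-5-[(2R)-2-methylbutanoyl]benzene-1,3-diyl]bis(methylene)}bis(6-ethyl-4-hydroxy-5-methyl-2H-pyran-2-one) (target), via quinone methide 11 (not isolated), via mono-adduct 12 (not isolated)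
Conditions: 10 added in portions to 4, 1,4-dioxane, 80 °C, N2 sweep; 1 M HCl
Reagents that add atoms: none
Why: On warming, zwitterionic 10 (C4 enolate, protonated nitrogen) expels dimethylamine by E1cB to give the ortho-quinone-methide-like 11, whose exocyclic CH2 is attacked by the unsubstituted ring carbon C3 of 4 in a conjugate (Michael/Friedel–Crafts-type) addition, and tautomerisation of both rings gives 12; the same sequence at the last ring C–H (C5) of 12 forms the second ArC–CH2 bond and gives 13. The closest known reaction type is the Mannich-base/quinone-methide alkylation (carba-Betti-type coupling) used for methylene-bridged acylphloroglucinol dimers and phloroglucinyl-pyrone heterodimers, which also mirrors the presumed biosynthetic bridging. No ring is closed and no stereocentre is formed; the (R)-centre next to the chelated aryl ketone is a spectator and should hold because the released amine is buffered as its salt with the acidic pyrone 4-OH groups. C- over O-alkylation is secured because phenol O-addition to 11 is reversible whereas C-addition is made irreversible by re-aromatisation, and site selectivity is secured because C3 and C5 of 4 are equivalent and are the only ring carbons that bear hydrogen, so two equivalents of 10 can give only one constitution and no over-alkylation. Pyrone homocoupling is held back because C3 of every pyrone already carries its CH2 arm and the protonated nitrogen acts as leaving group and not as donor for a retro-Mannich cleavage, while portionwise addition keeps 11 dilute and limits its self-cycloaddition.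

Compound list
1 | (R)-2-methylbutanoic acid | CC[C@@H](C)C(=O)O | starting material
2 | phloroglucinol (benzene-1,3,5-triol) | Oc1cc(O)cc(O)c1 | starting material
3 | (R)-2-methylbutanoyl chloride | CC[C@@H](C)C(=O)Cl | intermediate
4 | (R)-2-methyl-1-(2,4,6-trihydroxyphenyl)butan-1-one | CC[C@@H](C)C(=O)c1c(O)cc(O)cc1O | intermediate
5 | methyl 3-oxopentanoate | CCC(=O)CC(=O)OC | starting material
6 | N-methoxy-N-methylpropanamide | CCC(=O)N(C)OC | starting material
7 | methyl 4-methyl-3,5-dioxoheptanoate | CCC(=O)C(C)C(=O)CC(=O)OC | intermediate
8 | 6-ethyl-4-hydroxy-5-methyl-2H-pyran-2-one | CCc1oc(=O)cc(O)c1C | intermediate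
9 | bis(dimethylamino)methane | CN(C)CN(C)C | starting material
10 | 3-[(dimethylamino)methyl]-6-ethyl-4-hydroxy-5-methyl-2H-pyran-2-one | CCc1oc(=O)c(CN(C)C)c(O)c1C | intermediate
11 | 6-ethyl-5-methyl-3-methylidene-2H-pyran-2,4(3H)-dione (quinone methide) | CCC1=C(C)C(=O)C(=C)C(=O)O1 | intermediate
12 | 6-ethyl-4-hydroxy-5-methyl-3-{[2,4,6-trihydroxy-3-[(2R)-2-methylbutanoyl]phenyl]methyl}-2H-pyran-2-one (mono-adduct) | CCc1oc(=O)c(Cc2c(O)cc(O)c(C(=O)[C@H](C)CC)c2O)c(O)c1C | intermediate
13 | 3,3'-{[2,4,6-trihydroxy-5-[(2R)-2-methylbutanoyl]benzene-1,3-diyl]bis(methylene)}bis(6-ethyl-4-hydroxy-5-methyl-2H-pyran-2-one) | CCc1oc(=O)c(Cc2c(O)c(Cc3c(O)c(C)c(CC)oc3=O)c(O)c(C(=O)[C@H](C)CC)c2O)c(O)c1C | target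

Total step count: 5.
Longest linear sequence: 4 (steps 2, 3, 4 and 5, from 5 to 13).

Steps most likely to fail

1. Step 5.
- Risk: retro-Mannich amine transfer could be followed by pyrone–pyrone homocoupling. The quinone methide could undergo self-cycloaddition. The reaction could also stall after the first alkylation.
- Fallback: it sets out from 8 and replaces the amine by a carbon–sulfur leaving group. This group cannot act as a donor and is released by mild inorganic base at room temperature.
- Three-component thiomethylation of 8 (aqueous formaldehyde, thiophenol, cat. piperidine/AcOH, EtOH) should give the sulfide 6-ethyl-4-hydroxy-5-methyl-3-[(phenylsulfanyl)methyl]-2H-pyran-2-one F1.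
- Oxidation with mCPBA (2.2 equiv, CH2Cl2, 0 °C) should give the sulfone 3-[(benzenesulfonyl)methyl]-6-ethyl-4-hydroxy-5-methyl-2H-pyran-2-one F2.
- F2 (2.2 equiv), 4 and K2CO3 in MeCN at room temperature should lose benzenesulfinate to give 11. Compound 11 is trapped as in the main route, through 12.
- The fallback comes back to the route at 13.

2. Step 4.
- Risk: dimethylamine could be lost during concentration and isolation of the Mannich base, followed by homocoupling of the pyrone.
- Fallback: it sets out from 8, with 4 as partner, and isolates no precursor.
- Compound 8 (2.1 equiv) is added by syringe pump to 4, paraformaldehyde (2.2 equiv) and catalytic ethylenediammonium diacetate in THF at 50 °C.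
- Knoevenagel condensation then generates 11 directly in the presence of its trap, in a multicomponent carba-Betti-type coupling.
- It comes back to the route at 13 and makes no compound that the list does not hold (F0).

3. Step 1.
- Risk: enantiomeric purity could erode through ketene formation from the acid chloride or through Lewis-acid-promoted enolisation of the aryl ketone. A second acylation is also possible.
- Fallback: it sets out from 1 and 2 and replaces electrophilic aromatic substitution by an aryllithium addition.
- Compound 1 is coupled with N,O-dimethylhydroxylamine hydrochloride (CDI, CH2Cl2) to give the Weinreb amide (R)-N-methoxy-N,2-dimethylbutanamide F3.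
- Compound 2 is protected (MOMCl, iPr2NEt, CH2Cl2) as 1,3,5-tris(methoxymethoxy)benzene F4.
- Directed ortho-lithiation of F4 (n-BuLi, THF, 0 °C) and addition to F3 at −78 °C should give (R)-2-methyl-1-[2,4,6-tris(methoxymethoxy)phenyl]butan-1-one F5.
- HCl in MeOH at room temperature removes the three MOM groups.
- The fallback comes back to the route at 4.

Further compounds
F1 | step 5 | 6-ethyl-4-hydroxy-5-methyl-3-[(phenylsulfanyl)methyl]-2H-pyran-2-one | CCc1oc(=O)c(CSc2ccccc2)c(O)c1C
F2 | step 5 | 3-[(benzenesulfonyl)methyl]-6-ethyl-4-hydroxy-5-methyl-2H-pyran-2-one | CCc1oc(=O)c(CS(=O)(=O)c2ccccc2)c(O)c1C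
F0 | step 4 | none | none
F3 | step 1 | (R)-N-methoxy-N,2-dimethylbutanamide | CC[C@@H](C)C(=O)N(C)OC
F4 | step 1 | 1,3,5-tris(methoxymethoxy)benzene | COCOc1cc(OCOC)cc(OCOC)c1
F5 | step 1 | (R)-2-methyl-1-[2,4,6-tris(methoxymethoxy)phenyl]butan-1-one | CC[C@@H](C)C(=O)c1c(OCOC)cc(OCOC)cc1OCOC
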